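**Strategy.** Everything rests on disconnecting the C9–C10 bond of ring B (C5–C6–C7–C8–C9–C10) and re-attaching C9 to the formyl carbon C20: ring B is traced to a cycloheptene that still holds C20 as a ring atom. The key step, a Lewis-acid Meinwald (semipinacol) rearrangement of the C10–C20 α-epoxide, contracts this seven-membered ring to ring B, creates the quaternary C10 stereocentre trans to H5 and expels C20 as the axial aldehyde, exploiting the C9–C10–C20(=O) motif at the ring fusion. The precursor is a trans-fused bicyclo[5.4.0]undecene epoxide already carrying the C8 methylene, the C19 acetate and the butenolide side chain.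

Key step: step 17

Remark: locants C1–C20 are the labdane locants of the target (C17 exocyclic methylene carbon, C19 acetoxymethyl carbon, C20 formyl carbon); α is the face of C19, β the face of the C4 methyl group and of H5.
Assumption: the (R)-configured oxazaborolidinium catalyst of step 3 is taken to give the (1R,2S) adduct drawn; should the sense of induction be the opposite, its (S)-enantiomer is used.

Step 1
Reactants: 1 penta-1,4-dien-3-ol
Product: 2 (3E)-5-bromopenta-1,3-diene
Conditions: 48% aq. HBr, 0 °C
Reagents that add atoms: hydrogen bromide, Br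
Why: Protonation of the bis-allylic alcohol gives a pentadienyl cation that bromide captures at a terminus (SN1-type allylic substitution with allylic transposition) to give the conjugated (E)-bromodiene; no stereocentre is formed.

Step 2
Reactants: 2 (3E)-5-bromopenta-1,3-diene; 3 3-bromoprop-1-yne
Product: 5 (3E)-octa-1,3-dien-7-yne, via allenylmagnesium bromide 4 (not isolated)
Conditions: Mg, HgCl2 (1 mol%), Et2O, 0 °C; then 2, −20 °C → rt
Reagents that add atoms: none
Why: The allenyl Grignard reagent alkylates the primary allylic bromide through its γ-carbon (Grignard coupling, SE2′ at the reagent), and attack at either terminus of the pentadienyl unit gives the same linear (E)-dienyne; no stereocentre is formed.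

Step 3
Reactants: 5 (3E)-octa-1,3-dien-7-yne; 6 2-methylprop-2-enal
Product: 8 [(1R,2S)-2-(but-3-yn-1-yl)-1-methylcyclohex-3-en-1-yl]methanol, via aldehyde adduct 7 (not isolated)
Conditions: (R)-3,3-diphenyl-1-(2-methylphenyl)tetrahydro-1H,3H-pyrrolo[1,2-c][1,3,2]oxazaborole·HNTf2 (10 mol%), CH2Cl2, −78 °C; then NaBH4, MeOH, −78 → 0 °C
Reagents that add atoms: none
Why: In this enantioselective Lewis-acid-catalysed Diels–Alder reaction the 1-alkyl diene adds with ortho regiochemistry and endo orientation of the formyl group, so C4 and C5 are set together with C19 cis to the butynyl chain while the chiral oxazaborolidinium fixes the absolute sense, and borohydride then reduces the aldehyde in the same flask.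

Step 4
Reactants: 8 [(1R,2S)-2-(but-3-yn-1-yl)-1-methylcyclohex-3-en-1-yl]methanol
Product: 9 [2-(but-3-yn-1-yl)-3-methyl-7-oxabicyclo[4.1.0]heptan-3-yl]methanol (oxirane oxygen cis to CH2OH and to the butynyl chain)
Conditions: VO(acac)2 (5 mol%), t-BuOOH, CH2Cl2, 0 °C → rt
Reagents that add atoms: tert-butyl hydroperoxide, CC(C)(C)OO
Why: In this hydroxyl-directed vanadium-catalysed epoxidation of a cyclohex-3-enylmethanol the alkoxide-bound vanadium peroxide delivers oxygen to the face syn to CH2OH, which sets the α-epoxide at C1–C10 while the alkyne stays inert.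

Step 5
Reactants: 9 [2-(but-3-yn-1-yl)-3-methyl-7-oxabicyclo[4.1.0]heptan-3-yl]methanol (oxirane oxygen cis to CH2OH and to the butynyl chain)
Product: 10 (1S,2R,3R)-2-(but-3-yn-1-yl)-3-(hydroxymethyl)-3-methylcyclohexan-1-ol
Conditions: LiAlH4, THF, 0 → 50 °C
Reagents that add atoms: none
Why: Hydride opens the epoxide by SN2 attack at C1, the carbon remote from the substituted C5, in the trans-diaxial mode of the half-chair that keeps the butynyl chain pseudo-equatorial, so the oxygen stays on C10 (α) and the terminal alkyne survives.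

Step 6
Reactants: 10 (1S,2R,3R)-2-(but-3-yn-1-yl)-3-(hydroxymethyl)-3-methylcyclohexan-1-ol
Product: 11 (1S,2R,3R)-2-(but-3-yn-1-yl)-3-({[tert-butyl(dimethyl)silyl]oxy}methyl)-3-methylcyclohexan-1-ol
Conditions: t-BuMe2SiCl, imidazole, CH2Cl2, 0 °C
Reagents that add atoms: tert-butyldimethylsilyl chloride, CC(C)(C)[Si](C)(C)Cl
Why: Silyl ether formation is much faster at the primary C19 hydroxyl than at the hindered axial secondary hydroxyl on C10, which gives the mono-protected diol.

Step 7
Reactants: 11 (1S,2R,3R)-2-(but-3-yn-1-yl)-3-({[tert-butyl(dimethyl)silyl]oxy}methyl)-3-methylcyclohexan-1-ol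
Product: 12 (2R,3R)-2-(but-3-yn-1-yl)-3-({[tert-butyl(dimethyl)silyl]oxy}methyl)-3-methylcyclohexan-1-one
Conditions: Dess–Martin periodinane, pyridine, CH2Cl2, 0 °C → rt
Reagents that add atoms: none
Why: Dess–Martin oxidation converts the secondary alcohol into the C10 ketone under buffered, non-basic conditions that should not epimerise the adjacent C5 stereocentre.

Step 8
Reactants: 12 (2R,3R)-2-(but-3-yn-1-yl)-3-({[tert-butyl(dimethyl)silyl]oxy}methyl)-3-methylcyclohexan-1-one; 13 ethenylmagnesium bromide
Product: 14 (1R,2R,3R)-2-(but-3-yn-1-yl)-3-({[tert-butyl(dimethyl)silyl]oxy}methyl)-1-ethenyl-3-methylcyclohexan-1-ol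
Conditions: 13 (3 equiv), CeCl3, THF, −78 °C
Reagents that add atoms: none
Why: In this 1,2-addition of the vinylcerium reagent (Grignard addition with CeCl3 to suppress enolisation) the axial C19 group shields the axial trajectory of the chair that has the C5 chain equatorial, so equatorial attack sets C10 with the hydroxyl axial (α, cis to C19) and the vinyl group (C20) equatorial.

Step 9
Reactants: 14 (1R,2R,3R)-2-(but-3-yn-1-yl)-3-({[tert-butyl(dimethyl)silyl]oxy}methyl)-1-ethenyl-3-methylcyclohexan-1-ol
Product: 16 1-({[tert-butyl(dimethyl)silyl]oxy}methyl)-1-methyl-7-methylidene-1,2,3,4,7,8,9,9a-octahydro-4aH-benzo[7]annulen-4a-ol (trans-fused; 4a-OH cis to CH2OTBS; methyl cis to H9a), via triene 15 (not isolated)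
Conditions: (H2IMes)(PCy3)Cl2Ru=CHPh (second-generation Grubbs catalyst, 10 mol%), ethylene (1 atm), toluene, rt; then Ar purge, 80 °C
Reagents that add atoms: ethene, C=C
Why: In this tandem enyne cross-metathesis and ring-closing metathesis the ruthenium methylidene first turns the terminal alkyne into a 2-substituted buta-1,3-diene, whose monosubstituted terminus then closes onto the vinyl carbinol to form the C9=C20 bond of the seven-membered ring with the C8 methylene in place; no stereocentre changes.

Step 10
Reactants: 16 1-({[tert-butyl(dimethyl)silyl]oxy}methyl)-1-methyl-7-methylidene-1,2,3,4,7,8,9,9a-octahydro-4aH-benzo[7]annulen-4a-ol (trans-fused; 4a-OH cis to CH2OTBS; methyl cis to H9a); 17 1,1-dimethoxy-N,N-dimethylethanamine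
Product: 19 2-[4-({[tert-butyl(dimethyl)silyl]oxy}methyl)-4-methyl-7-methylidene-2,3,4,4a,5,6,7,8-octahydro-1H-benzo[7]annulen-8-yl]-N,N-dimethylacetamide (side chain cis to CH2OTBS; H4a cis to methyl and to H8), via ketene N,O-acetal 18 (not isolated)
Conditions: xylenes, 140 °C, MeOH distilled off
Reagents that add atoms: none
Why: In this Eschenmoser–Claisen rearrangement the tertiary allylic alcohol exchanges into the ketene N,O-acetal and the suprafacial [3,3]-shift across O–C10–C20=C9 relays the α-configured C10–O stereocentre to C9, forming the C9–C11 bond on the α face and the C10=C20 double bond.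

Step 11
Reactants: 19 2-[4-({[tert-butyl(dimethyl)silyl]oxy}methyl)-4-methyl-7-methylidene-2,3,4,4a,5,6,7,8-octahydro-1H-benzo[7]annulen-8-yl]-N,N-dimethylacetamide (side chain cis to CH2OTBS; H4a cis to methyl and to H8)
Product: 20 2-[4-({[tert-butyl(dimethyl)silyl]oxy}methyl)-4-methyl-7-methylidene-2,3,4,4a,5,6,7,8-octahydro-1H-benzo[7]annulen-8-yl]ethan-1-ol (configuration as in 19)
Conditions: LiEt3BH, THF, 0 °C → rt
Reagents that add atoms: none
Why: LiEt3BH reduces the tertiary amide to the primary alcohol with C–N cleavage (hydride reduction via the aldehyde) and leaves the silyl ether and the skipped diene untouched.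

Step 12
Reactants: 20 2-[4-({[tert-butyl(dimethyl)silyl]oxy}methyl)-4-methyl-7-methylidene-2,3,4,4a,5,6,7,8-octahydro-1H-benzo[7]annulen-8-yl]ethan-1-ol (configuration as in 19)
Product: 21 tert-butyl{[8-(2-iodoethyl)-4-methyl-7-methylidene-2,3,4,4a,5,6,7,8-octahydro-1H-benzo[7]annulen-4-yl]methoxy}dimethylsilane (configuration as in 19)
Conditions: I2, PPh3, imidazole, CH2Cl2, 0 °C
Reagents that add atoms: iodine, II
Why: Appel-type iodination converts the unhindered primary alcohol into the iodide by SN2 displacement of the oxyphosphonium group.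

Step 13
Reactants: 21 tert-butyl{[8-(2-iodoethyl)-4-methyl-7-methylidene-2,3,4,4a,5,6,7,8-octahydro-1H-benzo[7]annulen-4-yl]methoxy}dimethylsilane (configuration as in 19); 22 3-bromofuran-2(5H)-one
Product: 24 3-{2-[4-({[tert-butyl(dimethyl)silyl]oxy}methyl)-4-methyl-7-methylidene-2,3,4,4a,5,6,7,8-octahydro-1H-benzo[7]annulen-8-yl]ethyl}furan-2(5H)-one (configuration as in 19), via alkylzinc iodide 23 (not isolated)
Conditions: Zn dust, LiCl, THF, 40 °C; then 22, Pd(dppf)Cl2 (5 mol%), THF, 50 °C
Reagents that add atoms: none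
Why: In this Negishi coupling zinc insertion gives the primary alkylzinc iodide, which palladium catalysis joins to the α-bromobutenolide to forge C12–C13 and install the complete butenolide without touching the other alkenes.

Step 14
Reactants: 24 3-{2-[4-({[tert-butyl(dimethyl)silyl]oxy}methyl)-4-methyl-7-methylidene-2,3,4,4a,5,6,7,8-octahydro-1H-benzo[7]annulen-8-yl]ethyl}furan-2(5H)-one (configuration as in 19)
Product: 25 3-{2-[4-(hydroxymethyl)-4-methyl-7-methylidene-2,3,4,4a,5,6,7,8-octahydro-1H-benzo[7]annulen-8-yl]ethyl}furan-2(5H)-one (configuration as in 19)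
Conditions: HF·pyridine, pyridine, THF, 0 °C → rt
Reagents that add atoms: none
Why: Fluoride-mediated cleavage of the silyl ether under buffered, non-basic conditions frees the C19 hydroxyl while the base-sensitive butenolide survives.

Step 15
Reactants: 25 3-{2-[4-(hydroxymethyl)-4-methyl-7-methylidene-2,3,4,4a,5,6,7,8-octahydro-1H-benzo[7]annulen-8-yl]ethyl}furan-2(5H)-one (configuration as in 19)
Product: 26 3-{2-[9,9a-epoxy-4-(hydroxymethyl)-4-methyl-7-methylidenedecahydro-1H-benzo[7]annulen-8-yl]ethyl}furan-2(5H)-one (oxirane oxygen cis to CH2OH and to the side chain; trans to H4a)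
Conditions: VO(acac)2 (5 mol%), t-BuOOH, CH2Cl2, 0 °C
Reagents that add atoms: tert-butyl hydroperoxide, CC(C)(C)OO
Why: In this hydroxyl-directed vanadium-catalysed epoxidation the axial C19 hydroxyl, 1,3-diaxial to the α face of C10, delivers oxygen only to the trisubstituted C10=C20 alkene and from the α face, setting the C10 and C20 epoxide stereocentres, while the distant C8 methylene and the electron-poor butenolide alkene should not react.

Step 16
Reactants: 26 3-{2-[9,9a-epoxy-4-(hydroxymethyl)-4-methyl-7-methylidenedecahydro-1H-benzo[7]annulen-8-yl]ethyl}furan-2(5H)-one (oxirane oxygen cis to CH2OH and to the side chain; trans to H4a)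
Product: 27 {9,9a-epoxy-4-methyl-7-methylidene-8-[2-(2-oxo-2,5-dihydrofuran-3-yl)ethyl]decahydro-1H-benzo[7]annulen-4-yl}methyl acetate (configuration as in 26)
Conditions: Ac2O, pyridine, 4-(dimethylamino)pyridine (5 mol%), CH2Cl2, 0 °C
Reagents that add atoms: acetic anhydride, CC(=O)OC(C)=O
Why: Acylation of the primary alcohol (nucleophilic catalysis) installs the C19 acetate under basic conditions that leave the epoxide intact and removes the free hydroxyl before the Lewis-acid step.

Step 17
Reactants: 27 {9,9a-epoxy-4-methyl-7-methylidene-8-[2-(2-oxo-2,5-dihydrofuran-3-yl)ethyl]decahydro-1H-benzo[7]annulen-4-yl}methyl acetate (configuration as in 26)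
Product: 28 [(1R,4aR,5R,8aR)-4a-formyl-1-methyl-6-methylidene-5-[2-(2-oxo-2,5-dihydrofuran-3-yl)ethyl]decahydronaphthalen-1-yl]methyl acetate
Conditions: MeAl(OC6H2-2,6-tBu2-4-Br)2 (3 equiv, made from AlMe3 and 4-bromo-2,6-di-tert-butylphenol), CH2Cl2, −78 °C
Reagents that add atoms: none
Why: The bulky aluminium Lewis acid binds the epoxide oxygen, the C10–O bond ionises at the tertiary ring-fusion carbon and C9 shifts from C20 to C10 anti to the departing oxygen while C20 becomes the aldehyde (Meinwald rearrangement, a semipinacol 1,2-shift). The closest known reaction type is the ring contraction of 1-substituted cycloalkene oxides to 1-substituted cycloalkanecarbaldehydes promoted by bulky aluminium aryloxides. Ring B is closed by this suprafacial 1,2-alkyl shift, which replaces the C10–C20–C9 segment of the seven-membered ring by the direct C9–C10 bond of the cyclohexane and leaves C20 exocyclic. The only new stereocentre, C10, is controlled by the epoxide: the α-oxygen forces C9 onto the β face, so the formyl group ends α and trans to H5, and C9 migrates with retention. The step needs the alkyl shift to win over the hydride shift (which would give the C20 ketone), over elimination and over halohydrin pathways, and needs the C8 methylene, the acetate and the butenolide to survive; this should be secured by the halide-free, sterically demanding Lewis acid at −78 °C, by the high migratory aptitude of the secondary allylic C9 and by the syn placement of the acetate, which cannot open the epoxide from behind.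

Compound list
1 | penta-1,4-dien-3-ol | C=CC(O)C=C | starting material
2 | (3E)-5-bromopenta-1,3-diene | C=C/C=C/CBr | intermediate
3 | 3-bromoprop-1-yne | C#CCBr | starting material
4 | allenylmagnesium bromide (propa-1,2-dien-1-ylmagnesium bromide) | C=C=C[Mg]Br | intermediate
5 | (3E)-octa-1,3-dien-7-yne | C=C/C=C/CCC#C | intermediate
6 | 2-methylprop-2-enal | C=C(C)C=O | starting material
7 | aldehyde adduct: (1R,2S)-2-(but-3-yn-1-yl)-1-methylcyclohex-3-ene-1-carbaldehyde | C#CCC[C@H]1C=CCC[C@@]1(C)C=O | intermediate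
8 | [(1R,2S)-2-(but-3-yn-1-yl)-1-methylcyclohex-3-en-1-yl]methanol | C#CCC[C@H]1C=CCC[C@@]1(C)CO | intermediate
9 | [2-(but-3-yn-1-yl)-3-methyl-7-oxabicyclo[4.1.0]heptan-3-yl]methanol (oxirane oxygen cis to CH2OH and to the butynyl chain) | C#CCC[C@H]1[C@H]2O[C@H]2CC[C@@]1(C)CO | intermediate
10 | (1S,2R,3R)-2-(but-3-yn-1-yl)-3-(hydroxymethyl)-3-methylcyclohexan-1-ol | C#CCC[C@H]1[C@@H](O)CCC[C@@]1(C)CO | intermediate
11 | (1S,2R,3R)-2-(but-3-yn-1-yl)-3-({[tert-butyl(dimethyl)silyl]oxy}methyl)-3-methylcyclohexan-1-ol | C#CCC[C@H]1[C@@H](O)CCC[C@@]1(C)CO[Si](C)(C)C(C)(C)C | intermediate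
12 | (2R,3R)-2-(but-3-yn-1-yl)-3-({[tert-butyl(dimethyl)silyl]oxy}methyl)-3-methylcyclohexan-1-one | C#CCC[C@H]1C(=O)CCC[C@@]1(C)CO[Si](C)(C)C(C)(C)C | intermediate
13 | ethenylmagnesium bromide | C=C[Mg]Br | starting material
14 | (1R,2R,3R)-2-(but-3-yn-1-yl)-3-({[tert-butyl(dimethyl)silyl]oxy}methyl)-1-ethenyl-3-methylcyclohexan-1-ol | C#CCC[C@H]1[C@](O)(C=C)CCC[C@@]1(C)CO[Si](C)(C)C(C)(C)C | intermediate
15 | triene: (1R,2R,3R)-3-({[tert-butyl(dimethyl)silyl]oxy}methyl)-1-ethenyl-3-methyl-2-(3-methylidenepent-4-en-1-yl)cyclohexan-1-ol | C=CC(=C)CC[C@H]1[C@](O)(C=C)CCC[C@@]1(C)CO[Si](C)(C)C(C)(C)C | intermediate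
16 | 1-({[tert-butyl(dimethyl)silyl]oxy}methyl)-1-methyl-7-methylidene-1,2,3,4,7,8,9,9a-octahydro-4aH-benzo[7]annulen-4a-ol (trans-fused; 4a-OH cis to CH2OTBS; methyl cis to H9a) | C=C1CC[C@@H]2[C@](C)(CO[Si](C)(C)C(C)(C)C)CCC[C@@]2(O)C=C1 | intermediate
17 | 1,1-dimethoxy-N,N-dimethylethanamine | CC(OC)(OC)N(C)C | starting material
18 | ketene N,O-acetal: the 4a-O-[1-(dimethylamino)ethenyl] ether of 16 | C=C1CC[C@@H]2[C@](C)(CO[Si](C)(C)C(C)(C)C)CCC[C@@]2(OC(=C)N(C)C)C=C1 | intermediate
19 | 2-[4-({[tert-butyl(dimethyl)silyl]oxy}methyl)-4-methyl-7-methylidene-2,3,4,4a,5,6,7,8-octahydro-1H-benzo[7]annulen-8-yl]-N,N-dimethylacetamide (side chain cis to CH2OTBS; H4a cis to methyl and to H8) | C=C1CC[C@@H]2[C@](C)(CO[Si](C)(C)C(C)(C)C)CCCC2=C[C@@H]1CC(=O)N(C)C | intermediate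
20 | 2-[4-({[tert-butyl(dimethyl)silyl]oxy}methyl)-4-methyl-7-methylidene-2,3,4,4a,5,6,7,8-octahydro-1H-benzo[7]annulen-8-yl]ethan-1-ol (configuration as in 19) | C=C1CC[C@@H]2[C@](C)(CO[Si](C)(C)C(C)(C)C)CCCC2=C[C@@H]1CCO | intermediate
21 | tert-butyl{[8-(2-iodoethyl)-4-methyl-7-methylidene-2,3,4,4a,5,6,7,8-octahydro-1H-benzo[7]annulen-4-yl]methoxy}dimethylsilane (configuration as in 19) | C=C1CC[C@@H]2[C@](C)(CO[Si](C)(C)C(C)(C)C)CCCC2=C[C@@H]1CCI | intermediate
22 | 3-bromofuran-2(5H)-one | BrC1=CCOC1=O | starting material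
23 | alkylzinc iodide derived from 21 | C=C1CC[C@@H]2[C@](C)(CO[Si](C)(C)C(C)(C)C)CCCC2=C[C@@H]1CC[Zn]I | intermediate
24 | 3-{2-[4-({[tert-butyl(dimethyl)silyl]oxy}methyl)-4-methyl-7-methylidene-2,3,4,4a,5,6,7,8-octahydro-1H-benzo[7]annulen-8-yl]ethyl}furan-2(5H)-one (configuration as in 19) | C=C1CC[C@@H]2[C@](C)(CO[Si](C)(C)C(C)(C)C)CCCC2=C[C@@H]1CCC1=CCOC1=O | intermediate
25 | 3-{2-[4-(hydroxymethyl)-4-methyl-7-methylidene-2,3,4,4a,5,6,7,8-octahydro-1H-benzo[7]annulen-8-yl]ethyl}furan-2(5H)-one (configuration as in 19) | C=C1CC[C@@H]2[C@](C)(CO)CCCC2=C[C@@H]1CCC1=CCOC1=O | intermediate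
26 | 3-{2-[9,9a-epoxy-4-(hydroxymethyl)-4-methyl-7-methylidenedecahydro-1H-benzo[7]annulen-8-yl]ethyl}furan-2(5H)-one (oxirane oxygen cis to CH2OH and to the side chain; trans to H4a) | C=C1CC[C@@H]2[C@](C)(CO)CCC[C@]23O[C@@H]3[C@@H]1CCC1=CCOC1=O | intermediate
27 | {9,9a-epoxy-4-methyl-7-methylidene-8-[2-(2-oxo-2,5-dihydrofuran-3-yl)ethyl]decahydro-1H-benzo[7]annulen-4-yl}methyl acetate (configuration as in 26) | C=C1CC[C@@H]2[C@](C)(COC(C)=O)CCC[C@]23O[C@@H]3[C@@H]1CCC1=CCOC1=O | intermediate
28 | [(1R,4aR,5R,8aR)-4a-formyl-1-methyl-6-methylidene-5-[2-(2-oxo-2,5-dihydrofuran-3-yl)ethyl]decahydronaphthalen-1-yl]methyl acetate (19-acetoxy-20-oxo-ent-labda-8(17),13-dien-16,15-olide) | C=C1CC[C@@H]2[C@](C)(COC(C)=O)CCC[C@@]2(C=O)[C@@H]1CCC1=CCOC1=O | target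

Total step count: 17. Longest linear sequence: 17 steps (1 to 28); the other reactants 3, 6, 13, 17 and 22 are taken as commercial.

Steps most likely to fail

Step 17. A 1,2-hydride shift from C20 or proton loss from the C10 cation may outrun the C9 shift, and binding of the aluminium reagent to the lactone and acetate may stall the ionisation. The fallback is a stepwise halohydrin semipinacol ring contraction that sets out from 25 and comes back at 28. Acetylation of 25 (Ac2O, pyridine) should give the alkene acetate F1. Buffered mCPBA should epoxidise its C10=C20 bond from the less hindered β face to the β-epoxide F2. MgBr2·OEt2 should open this epoxide at the tertiary C10 with inversion to the trans-bromohydrin F3 (C10–Br α, C20–OH β). AgBF4 with 2,6-di-tert-butylpyridine should then ionise the tertiary bromide while C9 migrates anti to it from the β face, which again contracts the seven-membered ring to 28.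

Step 9. Direct exo ring-closing enyne metathesis to a six-membered ring may occur before ethylene has consumed the alkyne, or the ring may close through the 1,1-disubstituted alkene of the diene. The fallback sets out from 14 and comes back at 16; it builds the diene without any ruthenium carbene present. Molybdenum-catalysed α-selective hydrostannation of the alkyne of 14 (Bu3SnH, Mo(CO)3(CNtBu)3, THF, 55 °C) should give the α-vinylstannane F4. Stille coupling with vinyl bromide (Pd(PPh3)4, CuI, DMF) should give the triene 15, now isolated. A separate ring-closing metathesis ((H2IMes)Cl2Ru=CH(2-iPrOC6H4), second-generation Hoveyda–Grubbs catalyst, toluene, 80 °C) should then give 16.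

Step 10. Exchange of the hindered tertiary alcohol with the amide acetal may be too slow, and the dienyl carbinol may ionise or eliminate at 140 °C. The fallback sets out from 16 and comes back at 20; it replaces the thermal exchange by acylation and a low-temperature ester enolate rearrangement. Acylation of the potassium alkoxide of 16 (KN(SiMe3)2, then acetyl chloride, THF, −78 °C) should give the tertiary acetate F5. Ireland–Claisen rearrangement (LiN(iPr)2, t-BuMe2SiCl, THF/DMPU, −78 °C → rt, hydrolytic work-up) should transfer the C10–O configuration to C9 and give the carboxylic acid F6. LiAlH4 should reduce F6 to the alcohol 20.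

Further compounds
F1 | step 17 | alkene acetate: {4-methyl-7-methylidene-8-[2-(2-oxo-2,5-dihydrofuran-3-yl)ethyl]-2,3,4,4a,5,6,7,8-octahydro-1H-benzo[7]annulen-4-yl}methyl acetate (configuration as in 25) | C=C1CC[C@@H]2[C@](C)(COC(C)=O)CCCC2=C[C@@H]1CCC1=CCOC1=O
F2 | step 17 | β-epoxide: the 9,9a-epoxide of F1 with the oxirane oxygen trans to CH2OAc and cis to H4a | C=C1CC[C@@H]2[C@](C)(COC(C)=O)CCC[C@@]23O[C@H]3[C@@H]1CCC1=CCOC1=O
F3 | step 17 | trans-bromohydrin: {9a-bromo-9-hydroxy-4-methyl-7-methylidene-8-[2-(2-oxo-2,5-dihydrofuran-3-yl)ethyl]decahydro-1H-benzo[7]annulen-4-yl}methyl acetate (bromine cis to CH2OAc; hydroxyl trans to it) | C=C1CC[C@@H]2[C@](C)(COC(C)=O)CCC[C@@]2(Br)[C@@H](O)[C@@H]1CCC1=CCOC1=O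
F4 | step 9 | α-vinylstannane: (1R,2R,3R)-3-({[tert-butyl(dimethyl)silyl]oxy}methyl)-1-ethenyl-3-methyl-2-[3-(tributylstannyl)but-3-en-1-yl]cyclohexan-1-ol | C=C([Sn](CCCC)(CCCC)CCCC)CC[C@H]1[C@](O)(C=C)CCC[C@@]1(C)CO[Si](C)(C)C(C)(C)C
F5 | step 10 | tertiary acetate: the 4a-O-acetyl derivative of 16 | C=C1CC[C@@H]2[C@](C)(CO[Si](C)(C)C(C)(C)C)CCC[C@@]2(OC(C)=O)C=C1
F6 | step 10 | carboxylic acid: 2-[4-({[tert-butyl(dimethyl)silyl]oxy}methyl)-4-methyl-7-methylidene-2,3,4,4a,5,6,7,8-octahydro-1H-benzo[7]annulen-8-yl]acetic acid (configuration as in 19) | C=C1CC[C@@H]2[C@](C)(CO[Si](C)(C)C(C)(C)C)CCCC2=C[C@@H]1CC(=O)O
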